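The 14-membered carbocycle (C1–C14; C1 carries the lactone arm C15–C16, C4–C7 lie in the oxolane, C8 bears methylene C19, C11 and C12 are the carbinols) is opened at C9–C10. The unit C19H2=C8–C9–C10–C11(=O) is the γ,δ-unsaturated ketone that a Claisen rearrangement delivers, and the 2-substituted allyl part has two equivalent CH2 ends. Step 18 therefore turns a 14-membered cyclic enol ether, C11(=CH2)–O–CH2–C8(=CH2), made by methylenation of a macrolactone, into the carbocyclic C11 ketone in one thermal operation. An easy macrolactonisation thus replaces a difficult C–C ring closure, and quaternary C12 blocks enol-ether isomerisation.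

Key step: step 18

Remarks and assumptions
- Locants follow the target throughout: ring C1–C14, C15/C16/C17 = lactone α-carbon, carbonyl and exocyclic methylene, C18 = methyl on C4, C19 = methylene on C8, C20 = methyl on C12. TBS = tert-butyldimethylsilyl, TMS = trimethylsilyl, Bpin = 4,4,5,5-tetramethyl-1,3,2-dioxaborolan-2-yl, 9-BBN = 9-borabicyclo[3.3.1]nonane.
- Assumption: (S)-linalool and (R)-2-methylglycidol are bought in high enantiomeric purity, and the L-fructose-derived Shi ketone (prepared from L-sorbose) is available.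
- Precursor design: O12 is carried as a small TMS ether, which keeps the hindered lactone carbonyl open to the titanium methylidene. O2 and O16 are TBS ethers installed in one operation. The TMS ether and the primary TBS ether are later removed together. No second carbonyl group is present at the methylenation.
- The facial sense of the catalysts in steps 1, 9 and 22 is assigned from the usual models for those reactions, not from a worked precedent on these substrates.

Step 1
Reactants: 1 (S)-linalool
Product: 3 2-[(2R,5S)-5-ethenyl-5-methyloxolan-2-yl]propan-2-ol, via epoxy alcohol 2 (not isolated)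
Conditions: L-fructose-derived Shi ketone (30 mol %), Oxone (2KHSO5·KHSO4·K2SO4), K2CO3, Bu4NHSO4, MeCN/(MeO)2CH2/aq. buffer (pH 10.5), 0 °C; then CSA (cat.), CH2Cl2, 0 °C
Reagents that add atoms: potassium peroxymonosulfate (active component of Oxone), [K+].[O-]S(=O)(=O)OO
Why: Shi epoxidation by the chiral dioxirane takes the electron-rich trisubstituted alkene (the vinyl group is far less nucleophilic) through a spiro transition state to the 6S epoxide, and acid-catalysed 5-exo opening by the tertiary hydroxyl with inversion sets the future C7 as R, cis to the future C3 arm; the minor 6-endo tetrahydropyran isomer should be separable.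

Step 2
Reactants: 3 2-[(2R,5S)-5-ethenyl-5-methyloxolan-2-yl]propan-2-ol
Product: 5 2-[(2S,5R)-5-(2-hydroxypropan-2-yl)-2-methyloxolan-2-yl]ethan-1-ol, via alkylborane 4 (not isolated)
Conditions: 9-BBN, THF, 0 °C → rt; then NaOH, H2O2, 0 °C → rt
Reagents that add atoms: hydrogen peroxide, OO
Why: Anti-Markovnikov hydroboration–oxidation places boron on the terminal carbon of the only alkene and oxidation with retention gives the primary alcohol, no stereocentre being touched.

Step 3
Reactants: 5 2-[(2S,5R)-5-(2-hydroxypropan-2-yl)-2-methyloxolan-2-yl]ethan-1-ol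
Product: 6 2-[(2S,5R)-5-(2-hydroxypropan-2-yl)-2-methyloxolan-2-yl]acetaldehyde
Conditions: TEMPO (10 mol %), PhI(OAc)2, CH2Cl2, rt
Reagents that add atoms: none
Why: Oxoammonium (TEMPO) oxidation is selective for the primary alcohol, leaves the tertiary carbinol alone and stops at the aldehyde in the absence of water.

Step 4
Reactants: 7 (R)-2-methylglycidol
Product: 8 (2S)-2-methylhex-5-ene-1,2-diol
Conditions: CH2=CHCH2MgBr (2.5 equiv), CuI (10 mol %), THF, −30 → 0 °C; then 1 M HCl, 0 °C
Reagents that add atoms: allylmagnesium bromide, C=CC[Mg]Br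
Why: Copper-catalysed Grignard opening of the 2,2-disubstituted epoxide occurs by SN2 attack at its CH2 terminus, so the quaternary stereocentre (future C12) is untouched and only its CIP descriptor changes.

Step 5
Reactants: 8 (2S)-2-methylhex-5-ene-1,2-diol
Product: 10 (2S)-2-hydroxy-2-methylhex-5-enoic acid, via hydroxy aldehyde 9 (not isolated)
Conditions: TEMPO (cat.), NaOCl (cat.), NaClO2, MeCN/phosphate buffer (pH 6.7), 35 °C
Reagents that add atoms: sodium chlorite, [Na+].[O-]Cl=O
Why: TEMPO-catalysed chlorite oxidation takes the primary alcohol through the aldehyde to the acid, while the tertiary hydroxyl and the monosubstituted alkene are not oxidised.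

Step 6
Reactants: 10 (2S)-2-hydroxy-2-methylhex-5-enoic acid
Product: 11 (5S)-5-(but-3-en-1-yl)-2,2,5-trimethyl-1,3-dioxolan-4-one
Conditions: 2,2-dimethoxypropane, PPTS (cat.), CH2Cl2, 40 °C
Reagents that add atoms: 2,2-dimethoxypropane, COC(C)(C)OC
Why: Acid-catalysed acetalisation of the α-hydroxy acid closes the five-membered dioxolanone and so masks the tertiary hydroxyl and the carboxyl group in one operation.

Step 7
Reactants: 11 (5S)-5-(but-3-en-1-yl)-2,2,5-trimethyl-1,3-dioxolan-4-one
Product: 12 (2E)-5-[(4S)-2,2,4-trimethyl-5-oxo-1,3-dioxolan-4-yl]pent-2-en-1-yl acetate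
Conditions: (Z)-AcOCH2CH=CHCH2OAc (3 equiv), second-generation Grubbs catalyst RuCl2(=CHPh)(PCy3)(H2IMes) (5 mol %), CH2Cl2, 40 °C
Reagents that add atoms: (Z)-but-2-ene-1,4-diyl diacetate, CC(=O)OC/C=C\COC(C)=O
Why: Olefin cross-metathesis of the terminal alkene with an excess of the symmetrical allylic diacetate should give the internal allylic acetate mainly as the E isomer.

Step 8
Reactants: 12 (2E)-5-[(4S)-2,2,4-trimethyl-5-oxo-1,3-dioxolan-4-yl]pent-2-en-1-yl acetate
Product: 13 (5S)-2,2,5-trimethyl-5-[(3E)-5-Bpin-pent-3-en-1-yl]-1,3-dioxolan-4-one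
Conditions: B2pin2, Pd2(dba)3 (2.5 mol %), DMSO, 50 °C
Reagents that add atoms: bis(pinacolato)diboron, CC1(C)OB(OC1(C)C)B1OC(C)(C)C(C)(C)O1
Why: Miyaura-type allylic borylation proceeds through a π-allylpalladium acetate that equilibrates to the syn isomer and is borylated at the unsubstituted terminus, so the linear E allylboronate should result even from any Z acetate.

Step 9
Reactants: 6 2-[(2S,5R)-5-(2-hydroxypropan-2-yl)-2-methyloxolan-2-yl]acetaldehyde; 13 (5S)-2,2,5-trimethyl-5-[(3E)-5-Bpin-pent-3-en-1-yl]-1,3-dioxolan-4-one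
Product: 15 anti homoallylic alcohol (1R,2S) with vinyl on C1 and dioxolanone at C11/C12, via borate ester 14 (not isolated)
Conditions: (R)-TRIP phosphoric acid (10 mol %), 4 Å molecular sieves, toluene, −30 °C; then aq. NaHCO3
Reagents that add atoms: none
Why: Chiral phosphoric acid-catalysed allylboration goes through a closed chair (Zimmerman–Traxler) transition state with γ-attack, so the E boronate fixes the C1/C2 anti relationship, while the (R)-configured acid directs C1 to the Re face of the aldehyde and thereby sets 2S and 1R (the other anti diastereomer should be separable).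

Step 10
Reactants: 15 anti homoallylic alcohol (1R,2S)
Product: 17 triol with free 2-OH 16-OH and tertiary C8-OH, via alkylborane 16 (not isolated)
Conditions: 9-BBN (4 equiv), THF, 0 °C → rt; then NaBO3·4H2O, THF/H2O, rt
Reagents that add atoms: sodium perborate, [Na+].[Na+].O[B-]1(O)OO[B-](O)(O)OO1
Why: Hydroboration–oxidation with 9-BBN adds boron to C16 of the only alkene (C15=C16) without reducing the dioxolanone, and the near-neutral perborate oxidation should give the primary alcohol with the acylal intact.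

Step 11
Reactants: 17 triol
Product: 18 2,16-bis-TBS ether with free tertiary C8-OH
Conditions: TBSCl, imidazole, DMAP (cat.), DMF, 40 °C
Reagents that add atoms: tert-butyldimethylsilyl chloride, CC(C)(C)[Si](C)(C)Cl
Why: Silylation with TBSCl and imidazole reaches the primary and the secondary hydroxyl but not the tertiary carbinol, which stays free for the dehydration.

Step 12
Reactants: 18 2,16-bis-TBS ether with free tertiary C8-OH
Product: 19 isopropenyl compound (C8=C9)
Conditions: SOCl2, pyridine, CH2Cl2, −20 → 0 °C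
Reagents that add atoms: none
Why: Dehydration of the tertiary alcohol through its chlorosulfite by pyridine-mediated E2 elimination should take a proton from a methyl group in preference to the hindered C7–H next to the ring oxygen, giving the 1,1-disubstituted alkene.

Step 13
Reactants: 19 isopropenyl compound (C8=C9)
Product: 20 allylic alcohol (C19-OH)
Conditions: SeO2 (30 mol %), t-BuOOH, CH2Cl2, 0 °C → rt
Reagents that add atoms: selenium dioxide (oxygen carrier), O=[Se]=O; tert-butyl hydroperoxide (terminal oxidant), CC(C)(C)OO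
Why: SeO2 allylic oxidation (ene reaction at the terminal CH2, then [2,3]-sigmatropic shift of the allylseleninic acid) hydroxylates the allylic methyl group and returns the alkene to its 1,1-disubstituted position, the methyl C–H being preferred over the methine C7–H.

Step 14
Reactants: 20 allylic alcohol (C19-OH)
Product: 21 seco acid (C11 acid with free 12-OH and 19-OH)
Conditions: LiOH·H2O, THF/H2O, 0 °C → rt; then 0.5 M HCl to pH 4, 0 °C
Reagents that add atoms: lithium hydroxide, [Li+].[OH-]
Why: Saponification opens the dioxolanone at the acyl carbon and the hemiketal so formed loses acetone, freeing the C11 acid and the C12 hydroxyl while the silyl ethers are stable to base.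

Step 15
Reactants: 21 seco acid
Product: 23 14-membered macrolactone with free 12-OH, via mixed anhydride 22 (not isolated)
Conditions: 2,4,6-Cl3C6H2COCl, Et3N, THF, rt; then slow addition to DMAP, toluene, 80 °C (1 mM)
Reagents that add atoms: none
Why: In this Yamaguchi macrolactonisation the mixed anhydride is activated by DMAP and captured under high dilution by the primary allylic C19 hydroxyl, the tertiary C12 hydroxyl being too hindered to compete.

Step 16
Reactants: 23 14-membered macrolactone with free 12-OH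
Product: 24 12-O-TMS macrolactone
Conditions: TMSOTf, 2,6-lutidine, CH2Cl2, −78 → 0 °C
Reagents that add atoms: trimethylsilyl trifluoromethanesulfonate, C[Si](C)(C)OS(=O)(=O)C(F)(F)F
Why: A silyl triflate with a hindered base silylates the tertiary α-hydroxy lactone, removing the acidic proton before the titanium reagent is used while keeping the carbonyl accessible.

Step 17
Reactants: 24 12-O-TMS macrolactone
Product: 25 14-membered cyclic enol ether C11(=C10H2)–O–C19H2–C8(=C9H2)
Conditions: Cp2Ti(μ-CH2)(μ-Cl)AlMe2, pyridine (cat.), THF/toluene, −40 °C → rt; aq. NaOH quench; filtration through basic Al2O3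
Reagents that add atoms: Tebbe reagent, C[Al-]1(C)C[Ti](C2C=CC=C2)(C3C=CC=C3)[Cl+]1
Why: Tebbe methylenation proceeds by [2+2] cycloaddition of the titanium methylidene to the lactone carbonyl and cycloreversion to the enol ether, which cannot isomerise into the ring because C12 bears no hydrogen.

Step 18
Reactants: 25 14-membered cyclic enol ether
Product: 26 14-membered carbocyclic C11 ketone with C8 exocyclic methylene (C19)
Conditions: toluene (degassed, base-washed glass), Et3N (5 mol %), 110–130 °C
Reagents that add atoms: none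
Why: On heating, the allyl vinyl ether C10=C11–O–C19–C8=C9 undergoes a concerted, suprafacial [3,3]-sigmatropic (Claisen) shift through a six-membered transition state in which C9–C10 forms as O–C19 breaks. The closest known reaction type is the methylenation–Claisen conversion of lactones into carbocyclic ketones by way of 2-methylene oxacycles. The carbocycle is not made by an exo or endo cyclisation: O and C19 leave the 14-membered ring while C9 and C10 enter it, the ten-atom chain C12–C7 bridging positions 2 and 5 of the transition state, which either a chair or a boat can accommodate. No stereocentre is created, and C1, C2, C4, C7 and C12 are spectators. The step needs only constitutional control, and the substrate provides it: the oxygen on C11 fixes the ketone position, the two CH2 termini of the allyl unit are equivalent, and quaternary C12 excludes enol-ether isomerisation. The amine buffer and base-washed glass are there to suppress acid-induced hydrolysis or ionisation of the enol ether.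

Step 19
Reactants: 26 14-membered carbocyclic C11 ketone
Product: 27 keto diol (free 12-OH and 16-OH; 2-OTBS kept)
Conditions: HF·pyridine, pyridine, THF, 0 °C → rt
Reagents that add atoms: none
Why: Buffered HF·pyridine should cleave the unhindered primary TBS ether and the labile tertiary TMS ether much faster than the hindered secondary TBS ether at C2.

Step 20
Reactants: 27 keto diol
Product: 29 keto hydroxy acid (C16 acid; free 12-OH), via aldehyde 28 (not isolated)
Conditions: TEMPO (20 mol %), PhI(OAc)2, MeCN/H2O, rt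
Reagents that add atoms: water, O
Why: TEMPO/PhI(OAc)2 in aqueous acetonitrile oxidises the primary alcohol through the aldehyde hydrate to the acid, while the tertiary α-ketol, the ketone and the 1,1-disubstituted alkene should not be attacked.

Step 21
Reactants: 29 keto hydroxy acid
Product: 31 keto ε-lactone (C16 carbonyl to O12), via mixed anhydride 30 (not isolated)
Conditions: 2,4,6-Cl3C6H2COCl, Et3N, THF, rt; then DMAP, toluene, 60 °C (2 mM)
Reagents that add atoms: none
Why: Yamaguchi lactonisation transfers the acyl group through the acylpyridinium ion to the tertiary C12 hydroxyl, the only hydroxyl in the molecule, closing the seven-membered ring; tertiary α-ketols are a class known to be acylated under DMAP catalysis.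

Step 22
Reactants: 31 keto ε-lactone
Product: 33 11S hydroxy lactone, via catechol borate 32 (not isolated)
Conditions: (R)-2-methyl-CBS-oxazaborolidine (50 mol %), catecholborane, toluene, −78 → −40 °C; then MeOH, aq. work-up
Reagents that add atoms: none
Why: In this Corey–Bakshi–Shibata reduction the ketone binds to the oxazaborolidine anti to its larger flank (quaternary C12) and receives hydride on one face, which with the (R)-catalyst should give 11S; this is also the Felkin–Anh product with the C12–O bond anti to the incoming hydride, so reagent and substrate control agree.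

Step 23
Reactants: 33 11S hydroxy lactone
Product: 34 2,11-bis-TBS lactone
Conditions: TBSOTf, 2,6-lutidine, CH2Cl2, −40 → 0 °C
Reagents that add atoms: tert-butyldimethylsilyl trifluoromethanesulfonate, CC(C)(C)[Si](C)(C)OS(=O)(=O)C(F)(F)F
Why: Silyl triflate silylation of the hindered secondary alcohol blocks the hydroxyl so that no alkoxide next to the lactone oxygen (acyl migration) can form in the enolate step.

Step 24
Reactants: 34 2,11-bis-TBS lactone
Product: 37 bis-TBS α-methylene lactone, via Mannich base 35 (not isolated), via ammonium iodide 36 (not isolated)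
Conditions: LiN(i-Pr)2, THF, −78 °C; CH2=NMe2+ I−, −78 °C → rt; then MeI, MeOH, rt; then aq. NaHCO3, CH2Cl2, rt
Reagents that add atoms: Eschenmoser's salt, C=[N+](C)C.[I-]
Why: In the Eschenmoser methylenation the lithium enolate of the lactone (C15 is its only α-carbon) is aminomethylated in a Mannich reaction, the amine is quaternised and β-elimination of trimethylamine gives the exocyclic C15=C17 alkene.

Step 25
Reactants: 37 bis-TBS α-methylene lactone
Product: 38 CNP0289823.1
Conditions: HF·pyridine, THF, 0 °C → rt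
Reagents that add atoms: none
Why: Fluoride-driven desilylation removes both secondary TBS ethers under mildly acidic conditions that should spare the α-methylene lactone and avoid the acyl migration a basic fluoride source could cause.

Compound list
1 | (S)-linalool, (3S)-3,7-dimethylocta-1,6-dien-3-ol | C=C[C@@](C)(O)CCC=C(C)C | starting material
2 | (3S)-5-[(2S)-3,3-dimethyloxiran-2-yl]-3-methylpent-1-en-3-ol | C=C[C@@](C)(O)CC[C@@H]1OC1(C)C | intermediate
3 | 2-[(2R,5S)-5-ethenyl-5-methyloxolan-2-yl]propan-2-ol (cis-furanoid linalool oxide) | C=C[C@]1(C)CC[C@@H](O1)C(C)(C)O | intermediate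
4 | B-alkyl-9-BBN adduct of 3 (boron on the terminal carbon of the former vinyl group; stereocentres as in 3) | B1(C2CCCC1CCC2)CC[C@]3(C)CC[C@@H](O3)C(C)(C)O | intermediate
5 | 2-[(2S,5R)-5-(2-hydroxypropan-2-yl)-2-methyloxolan-2-yl]ethan-1-ol | OCC[C@]1(C)CC[C@@H](O1)C(C)(C)O | intermediate
6 | 2-[(2S,5R)-5-(2-hydroxypropan-2-yl)-2-methyloxolan-2-yl]acetaldehyde | O=CC[C@]1(C)CC[C@@H](O1)C(C)(C)O | intermediate
7 | (R)-2-methylglycidol, [(2R)-2-methyloxiran-2-yl]methanol | OC[C@]1(C)CO1 | starting material
8 | (2S)-2-methylhex-5-ene-1,2-diol | OC[C@](O)(C)CCC=C | intermediate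
9 | (2S)-2-hydroxy-2-methylhex-5-enal | O=C[C@](O)(C)CCC=C | intermediate
10 | (2S)-2-hydroxy-2-methylhex-5-enoic acid | OC(=O)[C@](O)(C)CCC=C | intermediate
11 | (5S)-5-(but-3-en-1-yl)-2,2,5-trimethyl-1,3-dioxolan-4-one | O=C1OC(C)(C)O[C@@]1(C)CCC=C | intermediate
12 | (2E)-5-[(4S)-2,2,4-trimethyl-5-oxo-1,3-dioxolan-4-yl]pent-2-en-1-yl acetate | O=C1OC(C)(C)O[C@@]1(C)CC/C=C/COC(C)=O | intermediate
13 | (5S)-2,2,5-trimethyl-5-[(3E)-5-(4,4,5,5-tetramethyl-1,3,2-dioxaborolan-2-yl)pent-3-en-1-yl]-1,3-dioxolan-4-one | O=C1OC(C)(C)O[C@@]1(C)CC/C=C/CB2OC(C)(C)C(C)(C)O2 | intermediate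
14 | 2-O-Bpin borate ester of 15 | O=C1OC(C)(C)O[C@@]1(C)CC[C@H](C=C)[C@@H](OB3OC(C)(C)C(C)(C)O3)C[C@]2(C)CC[C@@H](O2)C(C)(C)O | intermediate
15 | (5S)-5-[(3R,4S)-3-ethenyl-4-hydroxy-5-[(2S,5R)-5-(2-hydroxypropan-2-yl)-2-methyloxolan-2-yl]pentyl]-2,2,5-trimethyl-1,3-dioxolan-4-one | O=C1OC(C)(C)O[C@@]1(C)CC[C@H](C=C)[C@@H](O)C[C@]2(C)CC[C@@H](O2)C(C)(C)O | intermediate
16 | B-alkyl-9-BBN adduct of 15 (boron on C16; stereocentres as in 15) | O=C1OC(C)(C)O[C@@]1(C)CC[C@H](CCB3C4CCCC3CCC4)[C@@H](O)C[C@]2(C)CC[C@@H](O2)C(C)(C)O | intermediate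
17 | (5S)-5-[(3R,4S)-4-hydroxy-3-(2-hydroxyethyl)-5-[(2S,5R)-5-(2-hydroxypropan-2-yl)-2-methyloxolan-2-yl]pentyl]-2,2,5-trimethyl-1,3-dioxolan-4-one | O=C1OC(C)(C)O[C@@]1(C)CC[C@H](CCO)[C@@H](O)C[C@]2(C)CC[C@@H](O2)C(C)(C)O | intermediate
18 | (5S)-5-[(3R,4S)-4-(TBS-oxy)-3-[2-(TBS-oxy)ethyl]-5-[(2S,5R)-5-(2-hydroxypropan-2-yl)-2-methyloxolan-2-yl]pentyl]-2,2,5-trimethyl-1,3-dioxolan-4-one | O=C1OC(C)(C)O[C@@]1(C)CC[C@H](CCO[Si](C)(C)C(C)(C)C)[C@@H](O[Si](C)(C)C(C)(C)C)C[C@]2(C)CC[C@@H](O2)C(C)(C)O | intermediate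
19 | (5S)-5-[(3R,4S)-4-(TBS-oxy)-3-[2-(TBS-oxy)ethyl]-5-[(2S,5R)-2-methyl-5-(prop-1-en-2-yl)oxolan-2-yl]pentyl]-2,2,5-trimethyl-1,3-dioxolan-4-one | O=C1OC(C)(C)O[C@@]1(C)CC[C@H](CCO[Si](C)(C)C(C)(C)C)[C@@H](O[Si](C)(C)C(C)(C)C)C[C@]2(C)CC[C@@H](O2)C(C)=C | intermediate
20 | (5S)-5-[(3R,4S)-4-(TBS-oxy)-3-[2-(TBS-oxy)ethyl]-5-[(2S,5R)-5-(3-hydroxyprop-1-en-2-yl)-2-methyloxolan-2-yl]pentyl]-2,2,5-trimethyl-1,3-dioxolan-4-one | O=C1OC(C)(C)O[C@@]1(C)CC[C@H](CCO[Si](C)(C)C(C)(C)C)[C@@H](O[Si](C)(C)C(C)(C)C)C[C@]2(C)CC[C@@H](O2)C(=C)CO | intermediate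
21 | (2S,5R,6S)-6-(TBS-oxy)-5-[2-(TBS-oxy)ethyl]-2-hydroxy-7-[(2S,5R)-5-(3-hydroxyprop-1-en-2-yl)-2-methyloxolan-2-yl]-2-methylheptanoic acid | OC(=O)[C@](O)(C)CC[C@H](CCO[Si](C)(C)C(C)(C)C)[C@@H](O[Si](C)(C)C(C)(C)C)C[C@]1(C)CC[C@@H](O1)C(=C)CO | intermediate
22 | mixed anhydride of acid 21 with 2,4,6-trichlorobenzoic acid | O=C(OC(=O)c1c(Cl)cc(Cl)cc1Cl)[C@](O)(C)CC[C@H](CCO[Si](C)(C)C(C)(C)C)[C@@H](O[Si](C)(C)C(C)(C)C)C[C@]2(C)CC[C@@H](O2)C(=C)CO | intermediate
23 | (1R,2S,4S,7R,12S)-macrolactone: 14-membered ring C1–C8, C19H2, O, C11(=O), C12–C14; 4,7-oxolane bridge; 8-methylene (C9); 12-hydroxy-12-methyl; 2-OTBS; 1-(2-TBS-oxyethyl) | O[C@@]1(C)CC[C@H](CCO[Si](C)(C)C(C)(C)C)[C@@H](O[Si](C)(C)C(C)(C)C)C[C@]2(C)CC[C@@H](O2)C(=C)COC1=O | intermediate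
24 | 12-O-TMS ether of macrolactone 23 (1R,2S,4S,7R,12S) | C[Si](C)(C)O[C@@]1(C)CC[C@H](CCO[Si](C)(C)C(C)(C)C)[C@@H](O[Si](C)(C)C(C)(C)C)C[C@]2(C)CC[C@@H](O2)C(=C)COC1=C(=O) is not used; correct string: C[Si](C)(C)O[C@@]1(C)CC[C@H](CCO[Si](C)(C)C(C)(C)C)[C@@H](O[Si](C)(C)C(C)(C)C)C[C@]2(C)CC[C@@H](O2)C(=C)COC1=O | intermediate
25 | (1R,2S,4S,7R,12S)-14-membered 2-methylene oxacycle: as 24 with C11(=C10H2) in place of the lactone carbonyl (allyl vinyl ether C10=C11–O–C19–C8=C9) | C[Si](C)(C)O[C@@]1(C)CC[C@H](CCO[Si](C)(C)C(C)(C)C)[C@@H](O[Si](C)(C)C(C)(C)C)C[C@]2(C)CC[C@@H](O2)C(=C)COC1=C | intermediate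
26 | (1R,2S,4S,7R,12S)-14-membered carbocyclic ketone: C11 ketone; 8-methylene (C19); 4,7-oxolane bridge; 12-OTMS; 2-OTBS; 1-(2-TBS-oxyethyl) | C[Si](C)(C)O[C@@]1(C)CC[C@H](CCO[Si](C)(C)C(C)(C)C)[C@@H](O[Si](C)(C)C(C)(C)C)C[C@]2(C)CC[C@@H](O2)C(=C)CCC1=O | intermediate
27 | keto diol: as 26 with free 12-OH and 1-(2-hydroxyethyl); 2-OTBS | O[C@@]1(C)CC[C@H](CCO)[C@@H](O[Si](C)(C)C(C)(C)C)C[C@]2(C)CC[C@@H](O2)C(=C)CCC1=O | intermediate
28 | C16 aldehyde: as 27 with 1-(2-oxoethyl) | O[C@@]1(C)CC[C@H](CC=O)[C@@H](O[Si](C)(C)C(C)(C)C)C[C@]2(C)CC[C@@H](O2)C(=C)CCC1=O | intermediate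
29 | C16 acid: as 27 with 1-(carboxymethyl) | O[C@@]1(C)CC[C@H](CC(=O)O)[C@@H](O[Si](C)(C)C(C)(C)C)C[C@]2(C)CC[C@@H](O2)C(=C)CCC1=O | intermediate
30 | mixed anhydride of acid 29 with 2,4,6-trichlorobenzoic acid | O[C@@]1(C)CC[C@H](CC(=O)OC(=O)c3c(Cl)cc(Cl)cc3Cl)[C@@H](O[Si](C)(C)C(C)(C)C)C[C@]2(C)CC[C@@H](O2)C(=C)CCC1=O | intermediate
31 | (1R,2S,4S,7R,12S)-keto lactone: seven-membered lactone C1–C15H2–C16(=O)–O–C12 across the carbocycle; C11 ketone; 2-OTBS | C1C(=O)O[C@@]2(C)CC[C@H]1[C@@H](O[Si](C)(C)C(C)(C)C)C[C@]3(C)CC[C@@H](O3)C(=C)CCC2=O | intermediate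
32 | 11-O-catecholborate of 33 | C1C(=O)O[C@@]2(C)CC[C@H]1[C@@H](O[Si](C)(C)C(C)(C)C)C[C@]3(C)CC[C@@H](O3)C(=C)CC[C@@H]2OB4Oc5ccccc5O4 | intermediate
33 | (1R,2S,4S,7R,11S,12S)-11-hydroxy lactone; 2-OTBS | C1C(=O)O[C@@]2(C)CC[C@H]1[C@@H](O[Si](C)(C)C(C)(C)C)C[C@]3(C)CC[C@@H](O3)C(=C)CC[C@@H]2O | intermediate
34 | (1R,2S,4S,7R,11S,12S)-2,11-bis-OTBS lactone | C1C(=O)O[C@@]2(C)CC[C@H]1[C@@H](O[Si](C)(C)C(C)(C)C)C[C@]3(C)CC[C@@H](O3)C(=C)CC[C@@H]2O[Si](C)(C)C(C)(C)C | intermediate
35 | 15-(dimethylaminomethyl) derivative of 34 (C15 epimers) | CN(C)CC1C(=O)O[C@@]2(C)CC[C@H]1[C@@H](O[Si](C)(C)C(C)(C)C)C[C@]3(C)CC[C@@H](O3)C(=C)CC[C@@H]2O[Si](C)(C)C(C)(C)C | intermediate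
36 | trimethylammonium iodide from 35 | C[N+](C)(C)CC1C(=O)O[C@@]2(C)CC[C@H]1[C@@H](O[Si](C)(C)C(C)(C)C)C[C@]3(C)CC[C@@H](O3)C(=C)CC[C@@H]2O[Si](C)(C)C(C)(C)C.[I-] | intermediate
37 | (1R,2S,4S,7R,11S,12S)-2,11-bis-OTBS α-methylene lactone (C15=C17H2) | C=C1C(=O)O[C@@]2(C)CC[C@H]1[C@@H](O[Si](C)(C)C(C)(C)C)C[C@]3(C)CC[C@@H](O3)C(=C)CC[C@@H]2O[Si](C)(C)C(C)(C)C | intermediate
38 | CNP0289823.1: (1R,2S,4S,7R,11S,12S)-14-membered carbocycle with 4,7-oxolane bridge, 8-methylene, 2-OH, 11-OH and the α-methylene ε-lactone C1–C15(=C17H2)–C16(=O)–O–C12 | C=C1C(=O)O[C@@]2(C)CC[C@H]1[C@@H](O)C[C@]1(C)CC[C@@H](O1)C(=C)CC[C@@H]2O | target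

The SMILES of compound 24 is C[Si](C)(C)O[C@@]1(C)CC[C@H](CCO[Si](C)(C)C(C)(C)C)[C@@H](O[Si](C)(C)C(C)(C)C)C[C@]2(C)CC[C@@H](O2)C(=C)COC1=O.

Total step count: 25. Longest linear sequence: 22 steps (7 → 38 through steps 4–8 and 9–25); the linalool branch (steps 1–3) joins at step 9.

Steps most likely to fail

Step 18. The thermal rearrangement may be too slow in the macrocycle, so that the enol ether hydrolyses or ionises before the [3,3] shift takes place. The fallback sets out from 25 and uses i-Bu3Al in CH2Cl2 (−78 °C → rt). Aluminium coordination to the ether oxygen weakens the O–C19 bond and accelerates the rearrangement at low temperature, and the aluminium-bound ketone is then reduced in the same flask by β-hydride transfer. The product is the C11 carbinol F1 (both epimers), which Dess–Martin periodinane in CH2Cl2 oxidises to ketone 26, where the route is rejoined.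

Step 21. Acyl transfer to the hindered tertiary C12 hydroxyl may be outrun by intermolecular esterification or by base-induced α-ketol rearrangement at C11/C12. The fallback sets out from keto diol 27 and avoids acyl transfer altogether. TEMPO/PhI(OAc)2 in anhydrous CH2Cl2 oxidises the primary alcohol to the aldehyde, which is in ring–chain equilibrium with the seven-membered lactol F2. Without water the open aldehyde cannot go on to the acid, so oxidation of the lactol drains the equilibrium and gives lactone 31 directly (oxidative lactonisation). Steps 20 and 21 are replaced and the route is rejoined at 31.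

Step 13. The allylic oxidation may over-oxidise to the enal, attack the C7–H position, or cost the primary silyl ether under the acidic selenium conditions. The fallback sets out from 19 and replaces steps 13–15. Ene-type chlorination with hypochlorous acid (Ca(OCl)2, solid CO2, CH2Cl2/H2O, 0 °C) gives the 2-substituted allyl chloride F3. LiOH in THF/H2O at 0 °C then opens the dioxolanone to the chloro hydroxy acid F4. Cs2CO3 in DMF at high dilution (50 °C) closes the 14-membered ring by carboxylate alkylation and gives macrolactone 23, where the route is rejoined.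

Further compounds
F1 | step 18 | C11 carbinol corresponding to ketone 26 (both C11 epimers; 12-OTMS, 2-OTBS, 16-OTBS) | C[Si](C)(C)O[C@@]1(C)CC[C@H](CCO[Si](C)(C)C(C)(C)C)[C@@H](O[Si](C)(C)C(C)(C)C)C[C@]2(C)CC[C@@H](O2)C(=C)CCC1O
F2 | step 21 | seven-membered lactol (C16 hemiacetal to O12) of aldehyde 28 | C1C(O)O[C@@]2(C)CC[C@H]1[C@@H](O[Si](C)(C)C(C)(C)C)C[C@]3(C)CC[C@@H](O3)C(=C)CCC2=O
F3 | step 13 | allylic chloride: as 20 with C19–Cl in place of C19–OH | O=C1OC(C)(C)O[C@@]1(C)CC[C@H](CCO[Si](C)(C)C(C)(C)C)[C@@H](O[Si](C)(C)C(C)(C)C)C[C@]2(C)CC[C@@H](O2)C(=C)CCl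
F4 | step 13 | chloro hydroxy acid: as 21 with C19–Cl in place of C19–OH | OC(=O)[C@](O)(C)CC[C@H](CCO[Si](C)(C)C(C)(C)C)[C@@H](O[Si](C)(C)C(C)(C)C)C[C@]1(C)CC[C@@H](O1)C(=C)CCl
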